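**Retrosynthetic overview** (indene numbering of the target: C-1, C-2, C-3, C-3a, C-4 … C-7a)
1. Target 23 ⇐ vinyl epoxide 21: the trans-diaxial 5-OH/6-O-angelate pair beside the C-7 methylidene is released last by SN2 opening of a 5β,6β-epoxide with angelic acid; 21 ⇐ tertiary allylic alcohol 19 (directed epoxidation, syn-dehydration); the C-2 acetate comes from Mitsunobu inversion of 17.
2. Key disconnection: the C-2–C-3 bond of the five-membered ring; 17 ⇐ monocyclic ynal 15 + Me2Zn by nickel-catalysed alkylative alkyne–aldehyde cyclisation, which also brings in the ethylidene methyl carbon.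
3. Enabling feature: the five-membered ring (C-1, C-2, C-3, C-3a, C-7a) is a 2-alkylidenecyclopentanol. Carbinol carbon C-2 is bonded to C-3, which carries the exocyclic (Z)-ethylidene, the exact imprint of aldehyde + terminal alkyne + methyl. Its tether atoms C-3a and C-7a sit trans-diequatorial on the six-membered ring.
4. 15 ⇐ (S)-cryptone 4 (the six-membered ring is a p-menthane): conjugate alkynylation/enolate allylation set C-3a and C-7a; a second enone plus MeLi prepares C-5, C-6 and C-7; 4 ⇐ isovaleraldehyde + methyl vinyl ketone.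
5. Ring order: six-membered ring first (steps 1–2), five-membered ring in step 11, a temporary epoxide ring made in step 14 and opened in step 16.

Key step: step 11

Remark on notation: β is the ring face that carries the isopropyl group, α the opposite face; monocyclic intermediates keep the ring numbering of cryptone (C-1 former carbonyl carbon, C-4 isopropyl carbon), bicyclic ones use indene numbering; absolute configurations are those of the SMILES.

**Step 1**
Reactants: 1 3-methylbutanal; 2 but-3-en-2-one
Product: 3 (2S)-5-oxo-2-(propan-2-yl)hexanal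
Conditions: (S)-α,α-diphenylprolinol trimethylsilyl ether (5 mol%), ethyl 3,4-dihydroxybenzoate (20 mol%), neat, 4 °C
Reagents that add atoms: none
Why: Enamine-catalysed asymmetric Michael addition (first half of an organocatalytic Robinson annulation): the bulky diphenyl(silyloxy)methyl group shields one face of the (E)-enamine of 1, so the enone adds to the open face and the isopropyl-bearing centre should form as (S).

**Step 2**
Reactants: 3 (2S)-5-oxo-2-(propan-2-yl)hexanal
Product: 4 (S)-cryptone, (4S)-4-(propan-2-yl)cyclohex-2-en-1-one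
Conditions: LiOH (cat.), i-PrOH, rt
Reagents that add atoms: none
Why: Intramolecular aldol condensation (ring closure of the Robinson annulation) of the methyl ketone onto the aldehyde with E1cB dehydration; the mild hydroxide conditions should not epimerise the stereocentre, which becomes the γ-carbon of the enone.

**Step 3**
Reactants: 4 (S)-cryptone
Product: 5 4β-isopropyl-1-(trimethylsilyloxy)-3α-[(trimethylsilyl)ethynyl]cyclohex-1-ene
Conditions: Me3SiC≡CH, n-BuLi, THF, −78 °C; ZnBr2, −78 → 0 °C; then 4, Me3SiOTf, Et2O/THF, −78 → −40 °C; aq NaHCO3 work-up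
Reagents that add atoms: (trimethylsilyl)acetylene C#C[Si](C)(C)C; trimethylsilyl triflate C[Si](C)(C)OS(=O)(=O)C(F)(F)F
Why: Silyl-triflate-promoted conjugate addition of an alkynylzinc halide to an enone: axial attack anti to the neighbouring C-4 isopropyl group should set C-3 trans to it, and O-silylation stores the enolate regiospecifically.

**Step 4**
Reactants: 5 silyl enol ether
Product: 7 2β-allyl-4β-isopropyl-3α-[(trimethylsilyl)ethynyl]cyclohexan-1-one, via lithium enolate 6 (not isolated)
Conditions: MeLi, THF, 0 °C; then CH2=CHCH2I, DMPU, −78 → −20 °C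
Reagents that add atoms: allyl iodide C=CCI
Why: Regiospecific lithium enolate generation from the silyl enol ether with MeLi followed by C-allylation (enolate alkylation): the halide approaches anti to the adjacent alkynyl group, giving the all-trans, all-equatorial ketone, which is also the thermodynamic C-2 epimer.

**Step 5**
Reactants: 7 allyl ketone
Product: 9 2β-(2,2-dimethoxyethyl)-4β-isopropyl-3α-[(trimethylsilyl)ethynyl]cyclohexan-1-one, via keto aldehyde 8 (not isolated)
Conditions: O3, CH2Cl2/MeOH, −78 °C; Me2S, −78 °C → rt; then HC(OMe)3, PPTS (cat.), rt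
Reagents that add atoms: ozone O=[O+][O-] (oxygen of intermediate 8); trimethyl orthoformate COC(OC)OC (the two methoxy groups of 9)
Why: Ozonolysis of the terminal alkene (the silylalkyne reacts far more slowly) with reductive work-up, then chemoselective acetalisation of the aldehyde beside the hindered ketone; no stereocentre is touched.

**Step 6**
Reactants: 9 acetal ketone
Product: 11 2β-(2,2-dimethoxyethyl)-4β-isopropyl-3α-[(trimethylsilyl)ethynyl]cyclohex-5-en-1-one, via kinetic lithium enolate 10 (not isolated)
Conditions: LiN(i-Pr)2, THF, −78 °C; then PhS(Cl)=N-t-Bu, −78 °C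
Reagents that add atoms: none
Why: Kinetic deprotonation at the unsubstituted C-6 methylene rather than at tertiary C-2, then dehydrogenation of the lithium enolate with the sulfinimidoyl chloride (S-attack and syn-elimination at low temperature), should give the C-5/C-6 enone without epimerisation at C-2.

**Step 7**
Reactants: 11 enone
Product: 12 2β-(2,2-dimethoxyethyl)-4β-isopropyl-1α-methyl-3α-[(trimethylsilyl)ethynyl]cyclohex-5-en-1β-ol
Conditions: MeLi, Et2O, −78 °C; then H2O
Reagents that add atoms: methyllithium [Li]C
Why: 1,2-Addition of an organolithium to the enone carbonyl: attack along the equatorial trajectory on the α face, opposite the adjacent C-2 side chain, should give mainly the axial 1β tertiary alcohol (new stereocentre C-1, substrate control), and a minor epimer would be removed by chromatography.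

**Step 8**
Reactants: 12 tertiary alcohol
Product: 13 2β-(2,2-dimethoxyethyl)-3α-ethynyl-4β-isopropyl-1α-methylcyclohex-5-en-1β-ol
Conditions: K2CO3 (cat.), MeOH, rt
Reagents that add atoms: none
Why: Base-catalysed methanolysis of the alkynyl C–Si bond (protodesilylation), to which the acetal and the tertiary alcohol are inert.

**Step 9**
Reactants: 13 terminal alkyne
Product: 14 1β-triethylsilyl ether of 13
Conditions: Et3SiOTf, 2,6-lutidine, CH2Cl2, −78 → 0 °C
Reagents that add atoms: triethylsilyl triflate CC[Si](CC)(CC)OS(=O)(=O)C(F)(F)F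
Why: Silylation of a hindered tertiary alcohol with a silyl triflate and a hindered pyridine base; the ether prevents lactol formation with the aldehyde released next and keeps this oxygen away from the zinc reagent.

**Step 10**
Reactants: 14 silyl ether acetal
Product: 15 (3α-ethynyl-4β-isopropyl-1α-methyl-1β-triethylsilyloxycyclohex-5-en-2β-yl)acetaldehyde
Conditions: Et3SiOTf, 2,4,6-collidine, CH2Cl2, 0 °C; then H2O
Reagents that add atoms: water O
Why: Chemoselective acetal cleavage through a collidinium intermediate formed with the silyl triflate and hydrolysed by water, a non-acidic method under which the tertiary allylic silyl ether and the terminal alkyne should survive.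

**Step 11**
Reactants: 15 ynal
Product: 17 (3Z)-3-ethylidene-4β-isopropyl-7α-methyl-7β-(triethylsilyloxy)-2,3,3a,4,7,7a-hexahydro-1H-inden-2α-ol (trans-fused; H-3a β; H-7a α), via methylzinc alkoxide 16 (not isolated)
Conditions: Ni(cod)2 (10 mol%), Me2Zn (2.5 equiv), THF, 0 °C, slow addition of 15; then sat. aq NH4Cl
Reagents that add atoms: dimethylzinc C[Zn]C
Why: Zerovalent nickel binds the alkyne and the aldehyde of 15 and couples them by oxidative cyclisation to an oxanickelacyclopentene, which creates the C-2–C-3 bond; transmetalation with Me2Zn and C–C reductive elimination then put the methyl group on the distal alkyne carbon in the place nickel occupied, i.e. cis to the new ring bond, so the (Z)-ethylidene geometry follows from the mechanism (closest known reaction: the nickel-catalysed alkylative cyclisation of ynals with organozincs, known for terminal alkynes). The cyclopentane closes in the 5-exo-dig mode (the distal alkyne carbon ends exocyclic), and since the ethynyl and 2-oxoethyl arms are trans-diequatorial on the cyclohexene half-chair the ring fusion can only be trans. The new stereocentre C-2 is set by the metallacycle, which needs O–C-2–C-3=C close to coplanar: with the twist that the trans fusion imposes on the nascent five-membered ring only the C–O bond on the α face (cis to H-7a) reaches that plane, so the 2α-alcohol is expected and is inverted productively in step 12. The step needs alkyne–aldehyde coupling to beat direct methyl transfer to the aldehyde and alkyne oligomerisation; uncatalysed Me2Zn does not add to aldehydes at 0 °C, the five-membered intramolecular coupling is fast, 15 is added slowly to keep its concentration low, and the substrate offers nickel no enone, allylic ester or vinyl epoxide (the ring alkene and the tertiary silyl ether are inert). In one operation the last skeletal carbon is added, the hydrindane is closed, and the trisubstituted alkene geometry and the carbinol centre are fixed.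

**Step 12**
Reactants: 17 2α-alcohol
Product: 18 (3Z)-2β-acetoxy-3-ethylidene-4β-isopropyl-7α-methyl-7β-(triethylsilyloxy)-2,3,3a,4,7,7a-hexahydro-1H-indene
Conditions: PPh3, i-PrO2C–N=N–CO2i-Pr, AcOH, toluene, 0 °C → rt
Reagents that add atoms: acetic acid CC(=O)O
Why: Mitsunobu esterification: the oxyphosphonium salt of the 2α-alcohol is displaced by acetate in an SN2 step from the β face, which inverts C-2 and installs the acetate in one operation, helped by relief of allylic strain between the in-plane C–O bond and the (Z)-methyl group.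

**Step 13**
Reactants: 18 acetate silyl ether
Product: 19 (3Z)-2β-acetoxy-3-ethylidene-4β-isopropyl-7α-methyl-2,3,3a,4,7,7a-hexahydro-1H-inden-7β-ol
Conditions: HF·pyridine, pyridine, THF, 0 °C → rt
Reagents that add atoms: none
Why: Fluoride-mediated Si–O cleavage of the tertiary silyl ether under buffered conditions that leave the allylic acetate and both alkenes untouched.

**Step 14**
Reactants: 19 tertiary allylic alcohol
Product: 20 (3Z)-2β-acetoxy-5β,6β-epoxy-3-ethylidene-4β-isopropyl-7α-methyloctahydro-1H-inden-7β-ol
Conditions: VO(acac)2 (5 mol%), t-BuOOH, CH2Cl2, 0 °C → rt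
Reagents that add atoms: tert-butyl hydroperoxide CC(C)(C)OO
Why: Vanadium-catalysed hydroxyl-directed epoxidation: the axial 7β-hydroxyl delivers the peroxide oxygen to the β face of the adjacent C-5/C-6 alkene only (new stereocentres C-5 and C-6, substrate control), while the ethylidene, which has no free allylic hydroxyl, should not react.

**Step 15**
Reactants: 20 epoxy alcohol
Product: 21 (3Z)-2β-acetoxy-5β,6β-epoxy-3-ethylidene-4β-isopropyl-7-methylideneoctahydro-1H-indene
Conditions: Burgess reagent (MeO2C–N−–SO2–N+Et3), benzene, 50 °C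
Reagents that add atoms: none
Why: Burgess dehydration, a syn (Ei) elimination of the sulfamate ester: the only hydrogens syn to the axial 7β C–O bond are those of the methyl group (H-7a and H-6 are α), so the exocyclic methylidene should form and the epoxide stays intact.

**Step 16**
Reactants: 21 vinyl epoxide; 22 angelic acid
Product: 23 (2S,3Z,3aR,4S,5S,6S,7aR)-2-acetoxy-3-ethylidene-5-hydroxy-7-methylidene-4-(propan-2-yl)octahydro-1H-inden-6-yl (2Z)-2-methylbut-2-enoate
Conditions: 22 (5 equiv), i-Pr2NEt (0.3 equiv), toluene, 45 °C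
Reagents that add atoms: none
Why: Amine-catalysed SN2 opening of a vinyl epoxide by a carboxylic acid: attack at allylic C-6 from the α face is favoured by allylic activation and by the trans-diaxial (Fürst–Plattner) pathway, so C-6 is inverted to the α-angelate while the C-5 oxygen stays as the β-hydroxyl, and the near-neutral conditions should not isomerise the angelate to the tiglate.

**Compound list**
1 | 3-methylbutanal (isovaleraldehyde) | CC(C)CC=O | starting material
2 | but-3-en-2-one (methyl vinyl ketone) | C=CC(C)=O | starting material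
3 | (2S)-5-oxo-2-(propan-2-yl)hexanal | O=C[C@H](C(C)C)CCC(C)=O | intermediate
4 | (S)-cryptone, (4S)-4-(propan-2-yl)cyclohex-2-en-1-one | O=C1C=C[C@H](C(C)C)CC1 | intermediate
5 | 4β-isopropyl-1-(trimethylsilyloxy)-3α-[(trimethylsilyl)ethynyl]cyclohex-1-ene (3,4-trans) | C[Si](C)(C)OC1=C[C@@H](C#C[Si](C)(C)C)[C@H](C(C)C)CC1 | intermediate
6 | lithium enolate formed from 5 (C-1/C-2 enolate) | [Li+].[O-]C1=C[C@@H](C#C[Si](C)(C)C)[C@H](C(C)C)CC1 | intermediate
7 | 2β-allyl-4β-isopropyl-3α-[(trimethylsilyl)ethynyl]cyclohexan-1-one (all-trans) | O=C1[C@H](CC=C)[C@@H](C#C[Si](C)(C)C)[C@H](C(C)C)CC1 | intermediate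
8 | keto aldehyde: (4β-isopropyl-1-oxo-3α-[(trimethylsilyl)ethynyl]cyclohexan-2β-yl)acetaldehyde | O=C1[C@H](CC=O)[C@@H](C#C[Si](C)(C)C)[C@H](C(C)C)CC1 | intermediate
9 | 2β-(2,2-dimethoxyethyl)-4β-isopropyl-3α-[(trimethylsilyl)ethynyl]cyclohexan-1-one | O=C1[C@H](CC(OC)OC)[C@@H](C#C[Si](C)(C)C)[C@H](C(C)C)CC1 | intermediate
10 | kinetic lithium enolate of 9 (C-1/C-6 enolate) | [Li+].[O-]C=1[C@H](CC(OC)OC)[C@@H](C#C[Si](C)(C)C)[C@H](C(C)C)CC=1 | intermediate
11 | 2β-(2,2-dimethoxyethyl)-4β-isopropyl-3α-[(trimethylsilyl)ethynyl]cyclohex-5-en-1-one | O=C1[C@H](CC(OC)OC)[C@@H](C#C[Si](C)(C)C)[C@H](C(C)C)C=C1 | intermediate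
12 | 2β-(2,2-dimethoxyethyl)-4β-isopropyl-1α-methyl-3α-[(trimethylsilyl)ethynyl]cyclohex-5-en-1β-ol | C[C@@]1(O)[C@H](CC(OC)OC)[C@@H](C#C[Si](C)(C)C)[C@H](C(C)C)C=C1 | intermediate
13 | 2β-(2,2-dimethoxyethyl)-3α-ethynyl-4β-isopropyl-1α-methylcyclohex-5-en-1β-ol | C[C@@]1(O)[C@H](CC(OC)OC)[C@@H](C#C)[C@H](C(C)C)C=C1 | intermediate
14 | 1β-triethylsilyl ether of 13 | C[C@@]1(O[Si](CC)(CC)CC)[C@H](CC(OC)OC)[C@@H](C#C)[C@H](C(C)C)C=C1 | intermediate
15 | ynal: (3α-ethynyl-4β-isopropyl-1α-methyl-1β-triethylsilyloxycyclohex-5-en-2β-yl)acetaldehyde | C[C@@]1(O[Si](CC)(CC)CC)[C@H](CC=O)[C@@H](C#C)[C@H](C(C)C)C=C1 | intermediate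
16 | methylzinc alkoxide of 17 | C[C@@]1(O[Si](CC)(CC)CC)[C@@H]2C[C@@H](O[Zn]C)/C(=C\C)[C@H]2[C@H](C(C)C)C=C1 | intermediate
17 | (3Z)-3-ethylidene-4β-isopropyl-7α-methyl-7β-(triethylsilyloxy)-2,3,3a,4,7,7a-hexahydro-1H-inden-2α-ol (trans-fused, H-3a β, H-7a α) | C[C@@]1(O[Si](CC)(CC)CC)[C@@H]2C[C@@H](O)/C(=C\C)[C@H]2[C@H](C(C)C)C=C1 | intermediate
18 | (3Z)-2β-acetoxy-3-ethylidene-4β-isopropyl-7α-methyl-7β-(triethylsilyloxy)-2,3,3a,4,7,7a-hexahydro-1H-indene | C[C@@]1(O[Si](CC)(CC)CC)[C@@H]2C[C@H](OC(C)=O)/C(=C\C)[C@H]2[C@H](C(C)C)C=C1 | intermediate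
19 | (3Z)-2β-acetoxy-3-ethylidene-4β-isopropyl-7α-methyl-2,3,3a,4,7,7a-hexahydro-1H-inden-7β-ol | C[C@@]1(O)[C@@H]2C[C@H](OC(C)=O)/C(=C\C)[C@H]2[C@H](C(C)C)C=C1 | intermediate
20 | (3Z)-2β-acetoxy-5β,6β-epoxy-3-ethylidene-4β-isopropyl-7α-methyloctahydro-1H-inden-7β-ol | C[C@@]1(O)[C@@H]2C[C@H](OC(C)=O)/C(=C\C)[C@H]2[C@H](C(C)C)[C@@H]3O[C@@H]31 | intermediate
21 | (3Z)-2β-acetoxy-5β,6β-epoxy-3-ethylidene-4β-isopropyl-7-methylideneoctahydro-1H-indene | C=C1[C@@H]2C[C@H](OC(C)=O)/C(=C\C)[C@H]2[C@H](C(C)C)[C@@H]3O[C@@H]31 | intermediate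
22 | angelic acid, (2Z)-2-methylbut-2-enoic acid | C/C=C(/C)C(=O)O | starting material
23 | (2S,3Z,3aR,4S,5S,6S,7aR)-2-acetoxy-3-ethylidene-5-hydroxy-7-methylidene-4-(propan-2-yl)octahydro-1H-inden-6-yl (2Z)-2-methylbut-2-enoate (CNP0210397.1) | C=C1[C@@H]2C[C@H](OC(C)=O)/C(=C\C)[C@H]2[C@H](C(C)C)[C@H](O)[C@H]1OC(=O)/C(C)=C\C | target

**Step count and risks**
Total step count: 16. Longest linear sequence: 16 steps (fully linear from 1 and 2).

Steps most likely to fail:

1. Step 11. Nickel-mediated oligomerisation of the terminal alkyne, or direct methyl transfer to the aldehyde, may outrun closure of the strained trans-fused ring. The fallback sets out from 14 and forms the same C-2–C-3 bond by a Nozaki–Hiyama–Kishi reaction. Markovnikov hydration of the alkyne (Ph3PAuNTf2 cat., aqueous dioxane) should give methyl ketone F1. LiN(i-Pr)2 then MeI should give ethyl ketone F2. KN(SiMe3)2 and PhNTf2 should trap the (Z)-enolate as (Z)-enol triflate F3. Acetal cleavage as in step 10 gives aldehyde F4, and CrCl2 with catalytic NiCl2 in DMF should close the ring. The route is rejoined at 17; if the open transition state instead gives the 2β-alcohol F5, this is acetylated directly (Ac2O, DMAP) and the route is rejoined at 18.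

2. Step 16. Attack of the carboxylate at the methylidene terminus (allylic transposition), or slow addition accompanied by isomerisation of the angelate, may erode the final step. The fallback sets out from 21: acid-catalysed hydrolysis (HClO4 cat., THF/H2O, 0 °C) with the small nucleophile water should open the epoxide trans-diaxially at C-6 to the 5β,6α-diol F7. Mono-esterification of its allylic, less hindered 6-hydroxyl with the mixed anhydride from angelic acid 22 and 2,4,6-trichlorobenzoyl chloride (Et3N, toluene, 75 °C; Yamaguchi-type) returns to the route at 23.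

3. Step 12. Allylic transposition (SN2′ attack at the ethylidene carbon) or elimination of the activated alcohol may compete with direct displacement. The fallback sets out from 17: Dess–Martin periodinane should give the (Z)-enone F6. Reagent-controlled CBS reduction ((R)-2-methyl-CBS-oxazaborolidine, catecholborane, toluene, −78 °C) should deliver the 2β-alcohol F5, the compound already named in the first fallback. Acetylation (Ac2O, DMAP, pyridine) returns to the route at 18.

**Further compounds**
F1 | step 11 | methyl ketone: 3α-acetyl-2β-(2,2-dimethoxyethyl)-4β-isopropyl-1α-methyl-1β-(triethylsilyloxy)cyclohex-5-ene | C[C@@]1(O[Si](CC)(CC)CC)[C@H](CC(OC)OC)[C@@H](C(C)=O)[C@H](C(C)C)C=C1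
F2 | step 11 | ethyl ketone: 3α-propanoyl analogue of F1 | C[C@@]1(O[Si](CC)(CC)CC)[C@H](CC(OC)OC)[C@@H](C(=O)CC)[C@H](C(C)C)C=C1
F3 | step 11 | (Z)-enol triflate of F2 (triflate oxygen cis to the methyl group) | C[C@@]1(O[Si](CC)(CC)CC)[C@H](CC(OC)OC)[C@@H](/C(OS(=O)(=O)C(F)(F)F)=C/C)[C@H](C(C)C)C=C1
F4 | step 11 | aldehyde from F3 (acetal cleaved) | C[C@@]1(O[Si](CC)(CC)CC)[C@H](CC=O)[C@@H](/C(OS(=O)(=O)C(F)(F)F)=C/C)[C@H](C(C)C)C=C1
F5 | step 11 | 2β-alcohol, C-2 epimer of 17 | C[C@@]1(O[Si](CC)(CC)CC)[C@@H]2C[C@H](O)/C(=C\C)[C@H]2[C@H](C(C)C)C=C1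
F6 | step 12 | (3Z)-3-ethylidene-4β-isopropyl-7α-methyl-7β-(triethylsilyloxy)-1,3,3a,4,7,7a-hexahydro-2H-inden-2-one | C[C@@]1(O[Si](CC)(CC)CC)[C@@H]2CC(=O)/C(=C\C)[C@H]2[C@H](C(C)C)C=C1
F7 | step 16 | (3Z)-2β-acetoxy-3-ethylidene-4β-isopropyl-7-methylideneoctahydro-1H-indene-5β,6α-diol | C=C1[C@@H]2C[C@H](OC(C)=O)/C(=C\C)[C@H]2[C@H](C(C)C)[C@H](O)[C@H]1O
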